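**Structural features**

The target is a ten-membered carbocycle (C1–C10, germacrane numbering) fused through the C6–C7 bond to a butenolide (O–C6, C7=C11, C12=O); C6 and C7 belong to both rings and the tetrasubstituted C7=C11 alkene is exocyclic to the large ring. The large ring also holds a Z trisubstituted alkene (C4=C5, methyl C15) and an exocyclic methylene (C10=C14) next to the C1 carbinol. Of the three stereocentres, C6 (R, lactone oxygen) and C8 (S, acetate) both sit on sp2 C7 and are 1,3-related, whereas C1 (R, free allylic alcohol) is separated from C8 by C9 and C10 and from C6 by four ring bonds, with no rigid element to relay information. The fragile groups are: the C13 acetoxymethyl group on the α-carbon of the butenolide, an allylic acetate of the Morita–Baylis–Hillman type that is expelled when a nucleophile adds to C7 or when C6–H (γ to the lactone carbonyl and allylic to C4=C5) is removed; the Z alkene; the allylic C6–O lactone bond; and the medium ring itself, which invites transannular reactions under acid. The real difficulty is to close a ten-membered ring in the presence of these groups and to fix C1 relative to C6 and C8. The key step uses the position of the ring bond C2–C3 between C1, which at the ketone level makes C2 a β-keto ester carbon, and C3, the primary allylic terminus of the Z C3–C4=C5 unit, so that an enolate at C2 and a chloride at C3 close the ring without a lasting stereocentre and C1 is set afterwards by a catalyst. Name and SMILES of the target were compared and agree (1β-OH = 1R, 6α-O = 6R, 8α-OAc = 8S, 4Z), and the ring-closure substrate and product carry the same configurations, so no structure needed correction; one spectator group of the substrate was changed (see the remarks before the steps).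

**Logic of the disconnections**

31 ⇒ 30. The C1–H bond is cut (carbinol back to ketone). C1 is the one stereocentre that no neighbour can direct, and as a ketone it is what acidifies C2 for the ring closure. The gain is that the ring is closed without any C1 configuration to carry. The forward step must be a catalyst-controlled 1,2-reduction of an α-methylene ketone that leaves the butenolide and both acetates alone.

30 ⇒ 29 ⇒ 27. The C13 O–acetyl bond, the C2–carboxyl bond and the C13 O–benzyl bond are cut. An acetate at C13 would be a leaving group β to C11 during the base step, so the C13 oxygen is carried as a 4-methoxybenzyl ether through the ring closure. One acid treatment then removes this ether and the tert-butyl ester and causes decarboxylation. The gain is a stabilised carbanion site at C2 in 27 and no separate deprotection step. The demand is that the acid must not ionise the allylic C6–O bond or start a transannular cyclisation.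

27 ⇒ 26. The ring bond C2–C3 is cut. This removes the ten-membered ring and leaves an open chain in which every stereocentre except C1 is already in place and none is formed. The forward step needs C-alkylation by SN2 at a primary allylic carbon under high dilution, with a base weak enough to spare C6–H.

26 ⇒ 25 ⇒ 23 ⇒ 22 ⇒ 19 + 20. The C1–C2 bond is cut (zinc enolate plus aldehyde), and the C3–Cl bond is traced back to a silyl-protected C3–O bond. This detaches the two-carbon ester unit and postpones the reactive β-keto ester/enone and the allylic chloride to the last three operations before ring closure. The demand is a chemoselective chlorination of the primary allylic alcohol of 23 in the presence of the secondary one, and oxidation as the final step.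

19 ⇒ 18 ⇒ 17 ⇒ 16 ⇒ 11 + 15. The C8–C9 bond is cut. C8 becomes an aldehyde on the butenolide and the C9–C10(=C14)–C1 unit a 2-substituted allyl reagent. The gain is that C8 is set by a catalyst on a flat, electron-poor aldehyde. The demand is reagent control over the weak 1,3-bias from C6, and prompt acetylation of the new alcohol.

11 ⇒ 10. The C7–C8 bond is cut (the formyl carbon comes from CO). This reduces the problem to a β-iodobutenolide. The demand is a reductive carbonylation that does not reduce the C–I bond directly.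

10 ⇒ 9 ⇒ 8. The O–C6 and C7–I bonds are cut (iodolactonisation of a 2,3-dienoate), then C11–C12 (carbonylation of a propargylic carbonate). The tetrasubstituted alkene with its four different substituents is thus drawn from an alkyne. The demand is faithful centre-to-axis-to-centre transfer (net inversion at C6) and a short life for the Z-vinylallene 9.

8 ⇒ 7 ⇒ 4 + 5 (through 6). The C6–C7 bond is cut. C6 is set by a catalytic asymmetric alkynylation of an enal. The demand is Re-face addition without Z/E isomerisation of 4.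

4 ⇒ 3 ⇒ 2 ⇒ 1 and 15 ⇒ 14 ⇒ 13 ⇒ 12. The Z geometry of C4=C5 is taken from the ring of 1 by opening the lactone. The allyl reagent comes from the symmetrical diol 12 by monoprotection and substitution.

**Other disconnections considered**

Alternative 1: The cut is C6–C7 together with O–C12. In the forward sense CrCl2 with catalytic NiCl2 would convert the C7 iodide of the seco (Z)-β-iodoenoate enal A2 into an alkenylchromium species that adds to the C6 aldehyde, and the resulting alkoxide would lactonise onto the methyl ester to give A1. In its favour, it forms the bond that nature forms, builds the large ring and the butenolide in one operation, and works under non-basic conditions, so the C13 acetate can be carried through the ring closure; on this last point it is better than the chosen plan. Against it here, C6 is created during the macrocyclisation under substrate control from remote C8 and C1, a stereodefined tetrasubstituted iodoenoate next to the C8 stereocentre is hard to prepare, and the Z-enal must survive a large excess of a Lewis-acidic metal salt. On structure, both plans keep the Z alkene out of the reacting centre. On mechanism, the chosen plan creates no stereocentre in the ring closure, while this one creates the most sensitive one. On step economy, the alternative saves the separate butenolide construction but spends three steps after closure (ether cleavage, acetylation, desilylation), which is equal to the chosen plan.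

Alternative 2: The cut is C3–C4. Dicyclohexylborane would hydroborate the C2=C3 vinyl group of the seco iodide A4, and Pd(dppf)Cl2 with AsPh3 and K3PO4 would couple the C3 alkylborane with the (Z)-C4 iodide to give A3. In its favour, the coupling proceeds with retention at the preformed Z iodide, C1 is set on an open-chain precursor (better than a reduction on the macrocycle), and the O8/O13 acetonide ties up the C13 oxygen so that it cannot leave (equal to the ether used here). Against it, the hydroboration must choose the vinyl group over the C10=C14 methylene, reductive elimination from a palladacycle leading to a ten-membered ring competes with β-hydride elimination, and aqueous phosphate meets the acidic C6–H. On mechanism, the chosen plan relies on a simpler SN2 event. On step economy, the two are about equal (acetonide removal, bis-acetylation and desilylation after closure).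

Alternative 3: The cut is C8–C9. Me2AlCl (or MgBr2) would activate the C8 aldehyde of the formyl butenolide A6, and the isopropenyl terminus would add through C9 with transfer of a C14 hydrogen to give A5. In its favour, one step forms the ring, the C8 carbinol and the C10=C14 methylene, the chain comes from a cheap nerol-type precursor, and only acetylation and desilylation follow; on step economy it is better than the chosen plan. Against it, C8 is created in the ring closure under substrate control, hydrogen transfer from C1–H instead of C14 would give an enol ether, ten-membered carbonyl-ene closures are rare, and the Lewis acid can ionise the C13 acetate or the allylic lactone. On structure, it shares the butenolide aldehyde used here. On mechanism, it trades a catalyst-set C8 for a diastereoselective cyclisation of uncertain sense.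

Key step: step 20

Remarks. Abbreviations: TBDPS = tert-butyldiphenylsilyl, TBS = tert-butyldimethylsilyl, PMB = 4-methoxybenzyl; atom labels follow germacrane numbering.
- Compound 5 is taken as a catalogue item; otherwise it is one Williamson step from propargyl alcohol.
- The sense of induction of the BINOL–titanium and oxazaborolidine catalysts is assigned from the accepted models; each new carbinol is to be checked as its Mosher esters and the antipodal catalyst used if the sense is opposite. The ProPhenol enantiomer is chosen to deliver the required carbinol, which is likewise checked as its Mosher esters.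
- Substrate 26 is the ring-closure substrate with one spectator changed: the C13 oxygen is a PMB ether instead of an acetate; skeleton, leaving group and the bond formed are unchanged.

**Route**

Step 1
Reactants: 1 4-methylfuran-2(5H)-one
Product: 2 (2Z)-4-hydroxy-N-methoxy-N,3-dimethylbut-2-enamide
Conditions: MeNH(OMe)·HCl, Me3Al, CH2Cl2, 0 °C to rt; aq. potassium sodium tartrate
Reagents that add atoms: N,O-dimethylhydroxylamine hydrochloride, CNOC.Cl
Why: Aluminium-amide aminolysis of the lactone (Weinreb amide formation) opens the ring without touching the alkene, so the ring-enforced cis relation of the C6 carbonyl and the C3 oxygen becomes the Z geometry of C4=C5; the product is silylated at once because it can relactonise.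

Step 2
Reactants: 2 (2Z)-4-hydroxy-N-methoxy-N,3-dimethylbut-2-enamide
Product: 3 (2Z)-4-(TBDPSO)-N-methoxy-N,3-dimethylbut-2-enamide
Conditions: TBDPSCl, imidazole, DMF, 0 °C to rt
Reagents that add atoms: tert-butyl(chloro)diphenylsilane, CC(C)(C)[Si](Cl)(c1ccccc1)c1ccccc1
Why: Standard silylation of a primary alcohol; the TBDPS ether is chosen to outlast iodine, mild acid and the later selective removal of a TBS ether.

Step 3
Reactants: 3 (2Z)-4-(TBDPSO)-N-methoxy-N,3-dimethylbut-2-enamide
Product: 4 (2Z)-4-(TBDPSO)-3-methylbut-2-enal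
Conditions: iBu2AlH, THF, −78 °C; aq. potassium sodium tartrate
Reagents that add atoms: none
Why: Weinreb amide reduction stops at the aldehyde through the chelated tetrahedral intermediate; low temperature and neutral work-up should keep the Z geometry, and 4 is used without storage.

Step 4
Reactants: 4 (2Z)-4-(TBDPSO)-3-methylbut-2-enal; 5 4-methoxybenzyl prop-2-yn-1-yl ether
Product: 7 (4S,5Z)-7-(TBDPSO)-1-(PMBO)-6-methylhept-5-en-2-yn-4-ol, via alkynylzinc 6 (not isolated)
Conditions: Me2Zn, ProPhenol [2,6-bis{[2-(hydroxydiphenylmethyl)pyrrolidin-1-yl]methyl}-4-methylphenol] (20 mol %, the enantiomer that delivers the 4S alcohol), Ph3P=O (40 mol %), toluene, 4 °C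
Reagents that add atoms: none
Why: Catalytic asymmetric alkynylation of an enal by a zinc acetylide under dinuclear zinc–ProPhenol control; the ligand is to deliver the alkynyl group to the Re face of C6, giving the 4S carbinol (C6 of the target with the opposite spatial sense, as required by the net inversion in steps 6 and 7).

Step 5
Reactants: 7 (4S,5Z)-7-(TBDPSO)-1-(PMBO)-6-methylhept-5-en-2-yn-4-ol
Product: 8 (4S,5Z)-7-(TBDPSO)-1-(PMBO)-6-methylhept-5-en-2-yn-4-yl methyl carbonate
Conditions: ClCO2Me, pyridine, DMAP (cat.), CH2Cl2, 0 °C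
Reagents that add atoms: methyl chloroformate, COC(=O)Cl
Why: Acylation of the secondary alcohol with retention; a carbonate is preferred to a sulfonate because the carbinol is both allylic and propargylic and a sulfonate would ionise.

Step 6
Reactants: 8 (4S,5Z)-7-(TBDPSO)-1-(PMBO)-6-methylhept-5-en-2-yn-4-yl methyl carbonate
Product: 9 methyl (Ra,5Z)-7-(TBDPSO)-2-(PMBOCH2)-6-methylhepta-2,3,5-trienoate
Conditions: Pd2(dba)3·CHCl3 (2.5 mol %), PPh3 (10 mol %), CO (1 atm), MeOH–THF, 20 °C
Reagents that add atoms: carbon monoxide, [C-]#[O+]; methanol, CO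
Why: Palladium-catalysed carbonylation of a propargylic carbonate (anti SN2′ oxidative addition of zerovalent palladium at the alkyne, CO insertion, methanolysis) gives the 2,3-dienoate, and the anti course converts the 4S centre into the Ra axis. The C13 oxygen is an ether, not an ester, so the allenylpalladium and the product cannot ionise a second time. The Z-vinylallene 9 is kept at or below room temperature and used at once to avoid a [1,5]-hydrogen shift.

Step 7
Reactants: 9 methyl (Ra,5Z)-7-(TBDPSO)-2-(PMBOCH2)-6-methylhepta-2,3,5-trienoate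
Product: 10 (5R)-5-[(1Z)-3-(TBDPSO)-2-methylprop-1-en-1-yl]-4-iodo-3-(PMBOCH2)furan-2(5H)-one
Conditions: I2 (1.5 equiv), NaHCO3, MeCN–H2O (15:1), 0 °C to rt, dark
Reagents that add atoms: iodine, II; water, O
Why: Iodolactonisation of a 2,3-allenoate: iodine adds to the central allene carbon C7, the ester carbonyl oxygen attacks C6 on the face fixed by the axis, and the methyl group is lost as methanol. The Ra axis gives 6R, so the C6–O bond is re-formed on the face opposite to that of 7.

Step 8
Reactants: 10 (5R)-5-[(1Z)-3-(TBDPSO)-2-methylprop-1-en-1-yl]-4-iodo-3-(PMBOCH2)furan-2(5H)-one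
Product: 11 (2R)-2-[(1Z)-3-(TBDPSO)-2-methylprop-1-en-1-yl]-4-(PMBOCH2)-5-oxo-2,5-dihydrofuran-3-carbaldehyde
Conditions: Pd(PPh3)4 (5 mol %), CO (3 atm), Bu3SnH (1.1 equiv, syringe pump), THF, 50 °C
Reagents that add atoms: carbon monoxide, [C-]#[O+]
Why: Stille-type reductive carbonylation (formylation) of a vinyl iodide: oxidative addition, CO insertion and hydride transfer from tin; the β-iodobutenolide is a vinylogous acyl iodide and adds quickly to zerovalent palladium, and slow hydride addition under CO pressure limits direct reduction.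

Step 9
Reactants: 12 2-methylidenepropane-1,3-diol
Product: 13 2-(TBSOCH2)prop-2-en-1-ol
Conditions: NaH (1.0 equiv), THF, 0 °C; then TBSCl
Reagents that add atoms: tert-butyl(chloro)dimethylsilane, CC(C)(C)[Si](C)(C)Cl
Why: Monosilylation of a symmetrical diol through its sparingly soluble monosodium alkoxide.

Step 10
Reactants: 13 2-(TBSOCH2)prop-2-en-1-ol
Product: 14 2-(TBSOCH2)prop-2-en-1-yl methanesulfonate
Conditions: MsCl, Et3N, CH2Cl2, −10 °C
Reagents that add atoms: methanesulfonyl chloride, CS(=O)(=O)Cl
Why: Standard sulfonylation of a primary allylic alcohol; the mesylate is used crude.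

Step 11
Reactants: 14 2-(TBSOCH2)prop-2-en-1-yl methanesulfonate
Product: 15 tributyl[2-(TBSOCH2)prop-2-en-1-yl]stannane
Conditions: Bu3SnLi (from Bu3SnH and LiN(iPr)2), THF, −78 °C
Reagents that add atoms: tributyltin hydride, CCCC[SnH](CCCC)CCCC
Why: SN2 displacement of the allylic mesylate by the stannyl anion gives the 2-substituted allylstannane.

Step 12
Reactants: 11 (2R)-2-[(1Z)-3-(TBDPSO)-2-methylprop-1-en-1-yl]-4-(PMBOCH2)-5-oxo-2,5-dihydrofuran-3-carbaldehyde; 15 tributyl[2-(TBSOCH2)prop-2-en-1-yl]stannane
Product: 16 (5R)-4-[(1S)-1-hydroxy-3-(TBSOCH2)but-3-en-1-yl]-5-[(1Z)-3-(TBDPSO)-2-methylprop-1-en-1-yl]-3-(PMBOCH2)furan-2(5H)-one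
Conditions: (S)-BINOL (20 mol %), Ti(OiPr)4 (10 mol %), 4 Å molecular sieves, CH2Cl2, −20 °C; aq. NaHCO3
Reagents that add atoms: none
Why: Keck asymmetric allylation of an electron-poor conjugated aldehyde with a 2-substituted allylstannane; the (S)-BINOL–titanium complex should direct the allyl group to the Si face of C8 and give 8S, overriding the weak 1,3-bias from C6.

Step 13
Reactants: 16 (5R)-4-[(1S)-1-hydroxy-3-(TBSOCH2)but-3-en-1-yl]-5-[(1Z)-3-(TBDPSO)-2-methylprop-1-en-1-yl]-3-(PMBOCH2)furan-2(5H)-one
Product: 17 (1S)-1-{(2R)-2-[(1Z)-3-(TBDPSO)-2-methylprop-1-en-1-yl]-4-(PMBOCH2)-5-oxo-2,5-dihydrofuran-3-yl}-3-(TBSOCH2)but-3-en-1-yl acetate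
Conditions: Ac2O, pyridine, DMAP (cat.), CH2Cl2, 0 °C
Reagents that add atoms: acetic anhydride, CC(=O)OC(C)=O
Why: Acylation of the secondary alcohol installs the C8 acetate of the target; it is done at once and cold so that the free C8 hydroxyl cannot translactonise onto C12.

Step 14
Reactants: 17 (1S)-1-{(2R)-2-[(1Z)-3-(TBDPSO)-2-methylprop-1-en-1-yl]-4-(PMBOCH2)-5-oxo-2,5-dihydrofuran-3-yl}-3-(TBSOCH2)but-3-en-1-yl acetate
Product: 18 (1S)-1-{(2R)-2-[(1Z)-3-(TBDPSO)-2-methylprop-1-en-1-yl]-4-(PMBOCH2)-5-oxo-2,5-dihydrofuran-3-yl}-3-(hydroxymethyl)but-3-en-1-yl acetate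
Conditions: HF·pyridine, pyridine, THF, 0 °C
Reagents that add atoms: none
Why: Selective desilylation: the primary TBS ether is cleaved far faster than the TBDPS ether under buffered fluoride, and acetate, PMB ether and lactone are inert.

Step 15
Reactants: 18 (1S)-1-{(2R)-2-[(1Z)-3-(TBDPSO)-2-methylprop-1-en-1-yl]-4-(PMBOCH2)-5-oxo-2,5-dihydrofuran-3-yl}-3-(hydroxymethyl)but-3-en-1-yl acetate
Product: 19 (1S)-1-{(2R)-2-[(1Z)-3-(TBDPSO)-2-methylprop-1-en-1-yl]-4-(PMBOCH2)-5-oxo-2,5-dihydrofuran-3-yl}-3-formylbut-3-en-1-yl acetate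
Conditions: Dess–Martin periodinane, NaHCO3, CH2Cl2, 0 °C
Reagents that add atoms: none
Why: Dess–Martin oxidation of a primary allylic alcohol to the 2-substituted acrolein under buffered, non-basic conditions; 19 is used directly.

Step 16
Reactants: 19 (1S)-1-{(2R)-2-[(1Z)-3-(TBDPSO)-2-methylprop-1-en-1-yl]-4-(PMBOCH2)-5-oxo-2,5-dihydrofuran-3-yl}-3-formylbut-3-en-1-yl acetate; 20 tert-butyl bromoacetate
Product: 22 tert-butyl (6S)-6-acetoxy-3-hydroxy-4-methylidene-6-{(2R)-2-[(1Z)-3-(TBDPSO)-2-methylprop-1-en-1-yl]-4-(PMBOCH2)-5-oxo-2,5-dihydrofuran-3-yl}hexanoate (both C3 epimers), via Reformatsky reagent 21 (not isolated)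
Conditions: Zn (activated), 20, THF, 40 °C; then 19, THF, −20 to 0 °C; aq. NH4Cl
Reagents that add atoms: none
Why: Reformatsky addition: the preformed zinc enolate adds 1,2 to the enal and tolerates acetate, lactone and ethers; the C1 carbinol is formed as both epimers, which converge on oxidation in step 19.

Step 17
Reactants: 22 tert-butyl (6S)-6-acetoxy-3-hydroxy-4-methylidene-6-{(2R)-2-[(1Z)-3-(TBDPSO)-2-methylprop-1-en-1-yl]-4-(PMBOCH2)-5-oxo-2,5-dihydrofuran-3-yl}hexanoate
Product: 23 tert-butyl (6S)-6-acetoxy-3-hydroxy-6-{(2R)-2-[(1Z)-3-hydroxy-2-methylprop-1-en-1-yl]-4-(PMBOCH2)-5-oxo-2,5-dihydrofuran-3-yl}-4-methylidenehexanoate (both C3 epimers)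
Conditions: HF·pyridine (excess), THF, rt
Reagents that add atoms: none
Why: Fluoride cleavage of the primary TBDPS ether under acidic buffering, which avoids acetate migration and deprotonation at C6.

Step 18
Reactants: 23 tert-butyl (6S)-6-acetoxy-3-hydroxy-6-{(2R)-2-[(1Z)-3-hydroxy-2-methylprop-1-en-1-yl]-4-(PMBOCH2)-5-oxo-2,5-dihydrofuran-3-yl}-4-methylidenehexanoate
Product: 25 tert-butyl (6S)-6-acetoxy-6-{(2R)-2-[(1Z)-3-chloro-2-methylprop-1-en-1-yl]-4-(PMBOCH2)-5-oxo-2,5-dihydrofuran-3-yl}-3-hydroxy-4-methylidenehexanoate (both C3 epimers), via allylic mesylate 24 (not isolated)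
Conditions: MsCl (1.1 equiv), 2,4,6-collidine, LiCl, DMF, −20 to 0 °C
Reagents that add atoms: lithium chloride, [Li+].[Cl-]
Why: Collington–Meyers chlorination: the unhindered primary allylic alcohol is sulfonylated in preference to the hindered, hydrogen-bonded secondary β-hydroxy ester, and chloride displaces the mesylate by SN2 with the Z alkene intact.

Step 19
Reactants: 25 tert-butyl (6S)-6-acetoxy-6-{(2R)-2-[(1Z)-3-chloro-2-methylprop-1-en-1-yl]-4-(PMBOCH2)-5-oxo-2,5-dihydrofuran-3-yl}-3-hydroxy-4-methylidenehexanoate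
Product: 26 tert-butyl (6S)-6-acetoxy-6-{(2R)-2-[(1Z)-3-chloro-2-methylprop-1-en-1-yl]-4-(PMBOCH2)-5-oxo-2,5-dihydrofuran-3-yl}-4-methylidene-3-oxohexanoate
Conditions: Dess–Martin periodinane, NaHCO3, CH2Cl2, 0 °C
Reagents that add atoms: none
Why: Dess–Martin oxidation of the allylic β-hydroxy ester to the β-keto ester; the product is a Nazarov-type vinyl β-keto ester, so it is made last and taken straight into the ring closure.

Step 20
Reactants: 26 tert-butyl (6S)-6-acetoxy-6-{(2R)-2-[(1Z)-3-chloro-2-methylprop-1-en-1-yl]-4-(PMBOCH2)-5-oxo-2,5-dihydrofuran-3-yl}-4-methylidene-3-oxohexanoate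
Product: 27 tert-butyl (4Z,6R,8S)-8-acetoxy-13-(PMBO)-1-oxogermacra-4,7(11),10(14)-trien-6,12-olide-2-carboxylate (both C2 epimers)
Conditions: Cs2CO3 (3 equiv), CsI (1 equiv), MeCN, 40 °C, 26 added over 12 h (final 1 mM)
Reagents that add atoms: none
Why: Cs2CO3 deprotonates C2 of the β-keto ester, by several pK units the most acidic C–H, and the enolate displaces the primary allylic halide at C3 (the iodide formed in situ from the chloride) in an intramolecular SN2 C-alkylation; the closest known reaction type is macrocyclisation of β-keto ester or malonate enolates with allylic halides under high dilution. The one ring is closed in a 10-exo-tet mode, forming C2–C3. The only new stereocentre is C2, which is not controlled, is carried as both epimers and disappears on decarboxylation; C6 and C8 are not part of the reaction and the Z alkene is outside the reacting centre. The step needs C- over O-alkylation and SN2 over SN2′ (soft enolate, soft primary terminus, hindered C5), and ring closure over oligomerisation (slow addition; the Z alkene, the planar butenolide and the enone restrict the chain). It also needs the butenolide to survive: with a PMB ether instead of an acetate at C13 there is no leaving group β to C11, so conjugate addition of the enolate to C7 (6-exo-trig before closure, transannular after it) and deprotonation at C6 are reversible rather than ending in loss of acetate, and the irreversible SN2 closure drains these equilibria. A heterogeneous weak base and short contact time limit epimerisation at C6.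

Step 21
Reactants: 27 tert-butyl (4Z,6R,8S)-8-acetoxy-13-(PMBO)-1-oxogermacra-4,7(11),10(14)-trien-6,12-olide-2-carboxylate
Product: 29 (4Z,6R,8S)-8-acetoxy-13-hydroxy-1-oxogermacra-4,7(11),10(14)-trien-6,12-olide, via β-keto acid 28 (not isolated)
Conditions: CF3CO2H–CH2Cl2 (1:4), anisole (5 equiv), 0 °C to rt; then toluene, 50 °C
Reagents that add atoms: none
Why: Acidolysis removes the tert-butyl ester and the PMB ether in one operation (anisole traps the benzyl cation), and the β-keto acid decarboxylates through its cyclic transition state to the α-methylene ketone; the C6–O bond should resist ionisation because C6 carries the electron-poor butenolide carbon.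

Step 22
Reactants: 29 (4Z,6R,8S)-8-acetoxy-13-hydroxy-1-oxogermacra-4,7(11),10(14)-trien-6,12-olide
Product: 30 (4Z,6R,8S)-8,13-diacetoxy-1-oxogermacra-4,7(11),10(14)-trien-6,12-olide
Conditions: Ac2O, pyridine, CH2Cl2, 0 °C to rt (no DMAP)
Reagents that add atoms: acetic anhydride, CC(=O)OC(C)=O
Why: Acetylation of the primary C13 alcohol now that no base-mediated step remains; a nucleophilic catalyst is avoided because of the α-methylene ketone.

Step 23
Reactants: 30 (4Z,6R,8S)-8,13-diacetoxy-1-oxogermacra-4,7(11),10(14)-trien-6,12-olide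
Product: 31 (1R,4Z,6R,8S)-8,13-diacetoxy-1-hydroxygermacra-4,7(11),10(14)-trien-6,12-olide (8α,13-diacetoxy-1β-hydroxygermacra-4,7(11),10(14)-trien-6α,12-olide)
Conditions: (S)-2-methyl-CBS-oxazaborolidine [(S)-1-methyl-3,3-diphenyltetrahydro-1H,3H-pyrrolo[1,2-c][1,3,2]oxazaborole] (0.5 equiv), catecholborane (1.5 equiv), toluene, −78 °C
Reagents that add atoms: none
Why: Corey–Bakshi–Shibata reduction of an enone: the 2-substituted alkenyl flank (C10) acts as the large group and the C2 methylene as the small one, so the (S)-catalyst should deliver hydride to give 1R; low temperature favours the catalysed 1,2-reduction over conjugate reduction, and lactone and acetates are inert to catecholborane.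

**Compound list**

1 | 4-methylfuran-2(5H)-one | CC1=CC(=O)OC1 | starting material
2 | (2Z)-4-hydroxy-N-methoxy-N,3-dimethylbut-2-enamide | CON(C)C(=O)/C=C(/C)CO | intermediate
3 | (2Z)-4-(TBDPSO)-N-methoxy-N,3-dimethylbut-2-enamide | CON(C)C(=O)/C=C(/C)CO[Si](c1ccccc1)(c1ccccc1)C(C)(C)C | intermediate
4 | (2Z)-4-(TBDPSO)-3-methylbut-2-enal | O=C/C=C(/C)CO[Si](c1ccccc1)(c1ccccc1)C(C)(C)C | intermediate
5 | 4-methoxybenzyl prop-2-yn-1-yl ether | C#CCOCc1ccc(OC)cc1 | starting material
6 | methyl[3-(PMBO)prop-1-yn-1-yl]zinc | C[Zn]C#CCOCc1ccc(OC)cc1 | intermediate (not isolated)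
7 | (4S,5Z)-7-(TBDPSO)-1-(PMBO)-6-methylhept-5-en-2-yn-4-ol | COc1ccc(COCC#C[C@@H](O)/C=C(/C)CO[Si](c2ccccc2)(c2ccccc2)C(C)(C)C)cc1 | intermediate
8 | (4S,5Z)-7-(TBDPSO)-1-(PMBO)-6-methylhept-5-en-2-yn-4-yl methyl carbonate | COc1ccc(COCC#C[C@@H](OC(=O)OC)/C=C(/C)CO[Si](c2ccccc2)(c2ccccc2)C(C)(C)C)cc1 | intermediate
9 | methyl (Ra,5Z)-7-(TBDPSO)-2-(PMBOCH2)-6-methylhepta-2,3,5-trienoate | COC(=O)C(COCc1ccc(OC)cc1)=[C@]=C([H])/C=C(/C)CO[Si](c1ccccc1)(c1ccccc1)C(C)(C)C | intermediate
10 | (5R)-5-[(1Z)-3-(TBDPSO)-2-methylprop-1-en-1-yl]-4-iodo-3-(PMBOCH2)furan-2(5H)-one | O=C1O[C@H](/C=C(/C)CO[Si](c2ccccc2)(c2ccccc2)C(C)(C)C)C(I)=C1COCc1ccc(OC)cc1 | intermediate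
11 | (2R)-2-[(1Z)-3-(TBDPSO)-2-methylprop-1-en-1-yl]-4-(PMBOCH2)-5-oxo-2,5-dihydrofuran-3-carbaldehyde | O=CC1=C(COCc2ccc(OC)cc2)C(=O)O[C@@H]1/C=C(/C)CO[Si](c1ccccc1)(c1ccccc1)C(C)(C)C | intermediate
12 | 2-methylidenepropane-1,3-diol | C=C(CO)CO | starting material
13 | 2-(TBSOCH2)prop-2-en-1-ol | C=C(CO)CO[Si](C)(C)C(C)(C)C | intermediate
14 | 2-(TBSOCH2)prop-2-en-1-yl methanesulfonate | C=C(COS(C)(=O)=O)CO[Si](C)(C)C(C)(C)C | intermediate
15 | tributyl[2-(TBSOCH2)prop-2-en-1-yl]stannane | C=C(C[Sn](CCCC)(CCCC)CCCC)CO[Si](C)(C)C(C)(C)C | intermediate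
16 | (5R)-4-[(1S)-1-hydroxy-3-(TBSOCH2)but-3-en-1-yl]-5-[(1Z)-3-(TBDPSO)-2-methylprop-1-en-1-yl]-3-(PMBOCH2)furan-2(5H)-one | C=C(CO[Si](C)(C)C(C)(C)C)C[C@H](O)C1=C(COCc2ccc(OC)cc2)C(=O)O[C@@H]1/C=C(/C)CO[Si](c1ccccc1)(c1ccccc1)C(C)(C)C | intermediate
17 | (1S)-1-{(2R)-2-[(1Z)-3-(TBDPSO)-2-methylprop-1-en-1-yl]-4-(PMBOCH2)-5-oxo-2,5-dihydrofuran-3-yl}-3-(TBSOCH2)but-3-en-1-yl acetate | C=C(CO[Si](C)(C)C(C)(C)C)C[C@H](OC(C)=O)C1=C(COCc2ccc(OC)cc2)C(=O)O[C@@H]1/C=C(/C)CO[Si](c1ccccc1)(c1ccccc1)C(C)(C)C | intermediate
18 | (1S)-1-{(2R)-2-[(1Z)-3-(TBDPSO)-2-methylprop-1-en-1-yl]-4-(PMBOCH2)-5-oxo-2,5-dihydrofuran-3-yl}-3-(hydroxymethyl)but-3-en-1-yl acetate | C=C(CO)C[C@H](OC(C)=O)C1=C(COCc2ccc(OC)cc2)C(=O)O[C@@H]1/C=C(/C)CO[Si](c1ccccc1)(c1ccccc1)C(C)(C)C | intermediate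
19 | (1S)-1-{(2R)-2-[(1Z)-3-(TBDPSO)-2-methylprop-1-en-1-yl]-4-(PMBOCH2)-5-oxo-2,5-dihydrofuran-3-yl}-3-formylbut-3-en-1-yl acetate | C=C(C=O)C[C@H](OC(C)=O)C1=C(COCc2ccc(OC)cc2)C(=O)O[C@@H]1/C=C(/C)CO[Si](c1ccccc1)(c1ccccc1)C(C)(C)C | intermediate
20 | tert-butyl bromoacetate | CC(C)(C)OC(=O)CBr | starting material
21 | (2-tert-butoxy-2-oxoethyl)zinc bromide | CC(C)(C)OC(=O)C[Zn]Br | intermediate (not isolated)
22 | tert-butyl (6S)-6-acetoxy-3-hydroxy-4-methylidene-6-{(2R)-2-[(1Z)-3-(TBDPSO)-2-methylprop-1-en-1-yl]-4-(PMBOCH2)-5-oxo-2,5-dihydrofuran-3-yl}hexanoate (both C3 epimers) | CC(C)(C)OC(=O)CC(O)C(=C)C[C@H](OC(C)=O)C1=C(COCc2ccc(OC)cc2)C(=O)O[C@@H]1/C=C(/C)CO[Si](c1ccccc1)(c1ccccc1)C(C)(C)C | intermediate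
23 | tert-butyl (6S)-6-acetoxy-3-hydroxy-6-{(2R)-2-[(1Z)-3-hydroxy-2-methylprop-1-en-1-yl]-4-(PMBOCH2)-5-oxo-2,5-dihydrofuran-3-yl}-4-methylidenehexanoate (both C3 epimers) | CC(C)(C)OC(=O)CC(O)C(=C)C[C@H](OC(C)=O)C1=C(COCc2ccc(OC)cc2)C(=O)O[C@@H]1/C=C(/C)CO | intermediate
24 | tert-butyl (6S)-6-acetoxy-3-hydroxy-6-{(2R)-2-[(1Z)-3-(methanesulfonyloxy)-2-methylprop-1-en-1-yl]-4-(PMBOCH2)-5-oxo-2,5-dihydrofuran-3-yl}-4-methylidenehexanoate | CC(C)(C)OC(=O)CC(O)C(=C)C[C@H](OC(C)=O)C1=C(COCc2ccc(OC)cc2)C(=O)O[C@@H]1/C=C(/C)COS(C)(=O)=O | intermediate (not isolated)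
25 | tert-butyl (6S)-6-acetoxy-6-{(2R)-2-[(1Z)-3-chloro-2-methylprop-1-en-1-yl]-4-(PMBOCH2)-5-oxo-2,5-dihydrofuran-3-yl}-3-hydroxy-4-methylidenehexanoate (both C3 epimers) | CC(C)(C)OC(=O)CC(O)C(=C)C[C@H](OC(C)=O)C1=C(COCc2ccc(OC)cc2)C(=O)O[C@@H]1/C=C(/C)CCl | intermediate
26 | tert-butyl (6S)-6-acetoxy-6-{(2R)-2-[(1Z)-3-chloro-2-methylprop-1-en-1-yl]-4-(PMBOCH2)-5-oxo-2,5-dihydrofuran-3-yl}-4-methylidene-3-oxohexanoate | CC(C)(C)OC(=O)CC(=O)C(=C)C[C@H](OC(C)=O)C1=C(COCc2ccc(OC)cc2)C(=O)O[C@@H]1/C=C(/C)CCl | intermediate
27 | tert-butyl (4Z,6R,8S)-8-acetoxy-13-(PMBO)-1-oxogermacra-4,7(11),10(14)-trien-6,12-olide-2-carboxylate (both C2 epimers) | C=C1C[C@H](OC(C)=O)C2=C(COCc3ccc(OC)cc3)C(=O)O[C@@H]2/C=C(/C)CC(C(=O)OC(C)(C)C)C1=O | intermediate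
28 | (4Z,6R,8S)-8-acetoxy-13-hydroxy-1-oxogermacra-4,7(11),10(14)-trien-6,12-olide-2-carboxylic acid | C=C1C[C@H](OC(C)=O)C2=C(CO)C(=O)O[C@@H]2/C=C(/C)CC(C(=O)O)C1=O | intermediate (not isolated)
29 | (4Z,6R,8S)-8-acetoxy-13-hydroxy-1-oxogermacra-4,7(11),10(14)-trien-6,12-olide | C=C1C[C@H](OC(C)=O)C2=C(CO)C(=O)O[C@@H]2/C=C(/C)CCC1=O | intermediate
30 | (4Z,6R,8S)-8,13-diacetoxy-1-oxogermacra-4,7(11),10(14)-trien-6,12-olide | C=C1C[C@H](OC(C)=O)C2=C(COC(C)=O)C(=O)O[C@@H]2/C=C(/C)CCC1=O | intermediate
31 | (1R,4Z,6R,8S)-8,13-diacetoxy-1-hydroxygermacra-4,7(11),10(14)-trien-6,12-olide | C=C1C[C@H](OC(C)=O)C2=C(COC(C)=O)C(=O)O[C@@H]2/C=C(/C)CC[C@H]1O | target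

**Step count and least certain steps**

Total: 23 steps. Longest linear sequence: 20 steps (steps 1–8 and 12–23 from 1); the allyl reagent 15 is made in a three-step side branch (steps 9–11).

Step 20 (key step). The most likely failure is diversion of the C2 enolate: reversible conjugate addition at C7, deprotonation at C6 with epimerisation, O-alkylation, or intermolecular Michael addition to the vinyl ketone of a second molecule. Fallback: a neutral palladium-allyl ring closure of the same bond. It sets out from 23: selective methoxycarbonylation of the primary allylic alcohol (ClCO2Me, pyridine, −30 °C) would give the allylic methyl carbonate F1, and Dess–Martin oxidation the β-keto ester carbonate F2. Zerovalent palladium (Pd2(dba)3·CHCl3, dppe, THF, 40 °C, high dilution) would ionise only the carbonate, and the methoxide released deprotonates C2, which attacks the primary allyl terminus to give 27, where the fallback rejoins the route. The risk carried by this detour is syn/anti isomerisation of the allyl complex and hence loss of the Z geometry.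

Step 6. The likely failures are loss of stereochemical fidelity (a second SN2′ attack of zerovalent palladium on the allenylpalladium), ionisation through the allylic rather than the propargylic manifold, and a [1,5]-hydrogen shift of the Z-vinylallene on warming. Fallback: an allene-free sequence that keeps the C6–O bond. It sets out from 4 and 5: the step 4 conditions with the antipodal ligand would give the 4R propargylic alcohol F3; anti addition of I2 to the alkyne (CH2Cl2, dark) would give the (E)-diiodide F4. Carbonylative lactonisation (PdCl2(PPh3)2, CO, Et3N, THF) is expected to engage the C11 iodide, which is cis to the carbinol, and leave the C7 iodide, giving 10 with retention at C6, where the fallback rejoins.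

Step 7. The likely failures are attack of iodine on the trisubstituted alkene and leakage through a free pentadienyl cation, which would erode C6 and the Z geometry. Fallback: cyclise the acid instead of the ester with a milder halogen source. From 9, saponification (LiOH, THF–H2O, 0 °C) would give the allenoic acid F5, and CuBr2 in acetone–H2O at rt the bromobutenolide F6 by carboxylate-assisted bromolactonisation. The reductive carbonylation of step 8, applied to this bromide, returns the route at 11.

Step 12. The likely failures are a slow reaction and poor facial selectivity on a hindered aldehyde that carries several Lewis-basic sites. Fallback: addition without control, then oxidation and asymmetric reduction. From 14, LiBr in acetone would give the allylic bromide F7. An indium-mediated Barbier reaction of 11 with this bromide (In, THF–H2O) would give the C8 epimer mixture F8, Dess–Martin oxidation the ketone F9, and (R)-2-methyl-CBS-oxazaborolidine with catecholborane at −78 °C (butenolide carbon as the large group) the 8S alcohol 16, where the fallback rejoins.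

Step 23. The likely failures are poor facial selectivity if the conformation of the macrocycle opposes the catalyst, and competing conjugate reduction of the s-cis enone by catecholborane. Fallback: substrate-controlled reduction followed by inversion. From 30, Luche reduction (NaBH4, CeCl3, MeOH, −78 °C) is expected to favour one epimer. If this is the 1S alcohol F10, Mitsunobu inversion with formic acid (PPh3, diisopropyl azodicarboxylate, THF, 0 °C) would give the 1R formate F11, and KHCO3 in MeOH at 0 °C would cleave the formate selectively in the presence of the two acetates to give 31.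

**Further compounds**

F1 | step 20 | tert-butyl (6S)-6-acetoxy-3-hydroxy-6-{(2R)-2-[(1Z)-3-(methoxycarbonyloxy)-2-methylprop-1-en-1-yl]-4-(PMBOCH2)-5-oxo-2,5-dihydrofuran-3-yl}-4-methylidenehexanoate | CC(C)(C)OC(=O)CC(O)C(=C)C[C@H](OC(C)=O)C1=C(COCc2ccc(OC)cc2)C(=O)O[C@@H]1/C=C(/C)COC(=O)OC
F2 | step 20 | tert-butyl (6S)-6-acetoxy-6-{(2R)-2-[(1Z)-3-(methoxycarbonyloxy)-2-methylprop-1-en-1-yl]-4-(PMBOCH2)-5-oxo-2,5-dihydrofuran-3-yl}-4-methylidene-3-oxohexanoate | CC(C)(C)OC(=O)CC(=O)C(=C)C[C@H](OC(C)=O)C1=C(COCc2ccc(OC)cc2)C(=O)O[C@@H]1/C=C(/C)COC(=O)OC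
F3 | step 6 | (4R,5Z)-7-(TBDPSO)-1-(PMBO)-6-methylhept-5-en-2-yn-4-ol | COc1ccc(COCC#C[C@H](O)/C=C(/C)CO[Si](c2ccccc2)(c2ccccc2)C(C)(C)C)cc1
F4 | step 6 | (2E,4R,5Z)-7-(TBDPSO)-2,3-diiodo-1-(PMBO)-6-methylhepta-2,5-dien-4-ol | COc1ccc(COC/C(I)=C(\I)[C@H](O)/C=C(/C)CO[Si](c2ccccc2)(c2ccccc2)C(C)(C)C)cc1
F5 | step 7 | (Ra,5Z)-7-(TBDPSO)-2-(PMBOCH2)-6-methylhepta-2,3,5-trienoic acid | OC(=O)C(COCc1ccc(OC)cc1)=[C@]=C([H])/C=C(/C)CO[Si](c1ccccc1)(c1ccccc1)C(C)(C)C
F6 | step 7 | (5R)-4-bromo-5-[(1Z)-3-(TBDPSO)-2-methylprop-1-en-1-yl]-3-(PMBOCH2)furan-2(5H)-one | O=C1O[C@H](/C=C(/C)CO[Si](c2ccccc2)(c2ccccc2)C(C)(C)C)C(Br)=C1COCc1ccc(OC)cc1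
F7 | step 12 | [2-(bromomethyl)prop-2-en-1-yloxy](tert-butyl)dimethylsilane | C=C(CBr)CO[Si](C)(C)C(C)(C)C
F8 | step 12 | (5R)-4-[1-hydroxy-3-(TBSOCH2)but-3-en-1-yl]-5-[(1Z)-3-(TBDPSO)-2-methylprop-1-en-1-yl]-3-(PMBOCH2)furan-2(5H)-one (both carbinol epimers) | C=C(CO[Si](C)(C)C(C)(C)C)CC(O)C1=C(COCc2ccc(OC)cc2)C(=O)O[C@@H]1/C=C(/C)CO[Si](c1ccccc1)(c1ccccc1)C(C)(C)C
F9 | step 12 | (5R)-5-[(1Z)-3-(TBDPSO)-2-methylprop-1-en-1-yl]-3-(PMBOCH2)-4-[3-(TBSOCH2)but-3-enoyl]furan-2(5H)-one | C=C(CO[Si](C)(C)C(C)(C)C)CC(=O)C1=C(COCc2ccc(OC)cc2)C(=O)O[C@@H]1/C=C(/C)CO[Si](c1ccccc1)(c1ccccc1)C(C)(C)C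
F10 | step 23 | (1S,4Z,6R,8S)-8,13-diacetoxy-1-hydroxygermacra-4,7(11),10(14)-trien-6,12-olide | C=C1C[C@H](OC(C)=O)C2=C(COC(C)=O)C(=O)O[C@@H]2/C=C(/C)CC[C@@H]1O
F11 | step 23 | (1R,4Z,6R,8S)-8,13-diacetoxy-1-(formyloxy)germacra-4,7(11),10(14)-trien-6,12-olide | C=C1C[C@H](OC(C)=O)C2=C(COC(C)=O)C(=O)O[C@@H]2/C=C(/C)CC[C@H]1OC=O
A1 | alternative 1 | (1R,4Z,6R,8S)-13-acetoxy-1-(TBSO)-8-(PMBO)germacra-4,7(11),10(14)-trien-6,12-olide | C=C1C[C@H](OCc3ccc(OC)cc3)C2=C(COC(C)=O)C(=O)O[C@@H]2/C=C(/C)CC[C@H]1O[Si](C)(C)C(C)(C)C
A2 | alternative 1 | methyl (2Z,4S,7R,10Z)-2-(acetoxymethyl)-3-iodo-4-(PMBO)-7-(TBSO)-10-methyl-6-methylidene-12-oxododeca-2,10-dienoate | O=C/C=C(/C)CC[C@@H](O[Si](C)(C)C(C)(C)C)C(=C)C[C@H](OCc1ccc(OC)cc1)/C(I)=C(\COC(C)=O)C(=O)OC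
A3 | alternative 2 | (1R,4Z,6R,8S)-1-(TBSO)-8,13-(isopropylidenedioxy)germacra-4,7(11),10(14)-trien-6,12-olide | C=C1C[C@@H]2OC(C)(C)OCC3=C2[C@@H](/C=C(/C)CC[C@H]1O[Si](C)(C)C(C)(C)C)OC3=O
A4 | alternative 2 | 3,4-seco precursor of A3 with a C2=C3 vinyl group and a (Z)-C4 iodide | C=C[C@@H](O[Si](C)(C)C(C)(C)C)C(=C)C[C@@H]1OC(C)(C)OCC2=C1[C@@H](/C=C(/C)I)OC2=O
A5 | alternative 3 | (1R,4Z,6R,8S)-13-acetoxy-1-(TBSO)-8-hydroxygermacra-4,7(11),10(14)-trien-6,12-olide | C=C1C[C@H](O)C2=C(COC(C)=O)C(=O)O[C@@H]2/C=C(/C)CC[C@H]1O[Si](C)(C)C(C)(C)C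
A6 | alternative 3 | 8,9-seco precursor of A5: (2R)-4-(acetoxymethyl)-2-[(1Z,5R)-5-(TBSO)-2,6-dimethylhepta-1,6-dien-1-yl]-5-oxo-2,5-dihydrofuran-3-carbaldehyde | O=CC1=C(COC(C)=O)C(=O)O[C@@H]1/C=C(/C)CC[C@@H](O[Si](C)(C)C(C)(C)C)C(C)=C
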